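Assumption: the target has no stereocentre and no stereogenic double bond, so it is achiral and the one structure drawn is the only stereoisomer; no enantiocontrol is needed.

**Retrosynthetic overview**
1. The benzene ring is bought complete as 2',6'-dihydroxyacetophenone 1 and masked as its bis-MOM ether 2; the C16 chain is bought as methyl palmitate 3.
2. Key C–C disconnection: C2–C3 of the acyclic 1,3-diketone (sodium salt 4, free diketone 5), made by an intermolecular crossed Claisen condensation of the enolate of 2 with 3.
3. Last disconnection: O1–C2 of the pyranone; acid unmasks 5 to dihydroxy diketone 6, which closes to hemiketal 7 and dehydrates to target 8.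
4. Ring order: the benzene ring is present from the start; the pyranone ring is formed last, in the only ring-forming step.

**Route**

Step 1
Reactants: 1 2',6'-dihydroxyacetophenone
Product: 2 1-[2,6-bis(methoxymethoxy)phenyl]ethan-1-one
Conditions: NaH (2.5 equiv), DMF, 0 °C; then MOMCl (2.5 equiv), 0 °C to rt
Reagents that add atoms: chloromethyl methyl ether (MOMCl), COCCl
Why: Williamson-type O-alkylation of the bis-phenoxide with a highly reactive α-chloro ether; full deprotonation by NaH breaks the hydrogen bond to the ketone that would otherwise slow the second etherification.

Step 2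
Reactants: 2 1-[2,6-bis(methoxymethoxy)phenyl]ethan-1-one, 3 methyl hexadecanoate (methyl palmitate, 1.5 equiv)
Product: 5 1-[2,6-bis(methoxymethoxy)phenyl]octadecane-1,3-dione, via sodium diketonate 4 (not isolated)
Conditions: NaH (3 equiv), THF, reflux; then 1 M aq. HCl, 0 °C, to pH 5
Reagents that add atoms: none
Why: Crossed Claisen condensation in which the more acidic methyl ketone is enolised in preference to the ester, its di-ortho-substituted carbonyl is too hindered for self-aldol, and irreversible deprotonation of the β-diketone to 4 drives the equilibrium; the MOM ethers are inert to base and to the cold pH 5 quench.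

Step 3
Reactants: 5 1-[2,6-bis(methoxymethoxy)phenyl]octadecane-1,3-dione
Product: 8 5-hydroxy-2-pentadecyl-4H-chromen-4-one, via dihydroxy diketone 6 (not isolated), via cyclic hemiketal 7 (not isolated)
Conditions: 3 M HCl in MeOH, reflux, 3 h
Reagents that add atoms: none
Why: Acid-catalysed acetal solvolysis frees both phenols, one of the two equivalent hydroxyls adds to the C3 ketone (6-membered hemiketalisation), and acid-catalysed dehydration gives the conjugated 4-pyranone (cyclodehydration of a 2-hydroxyaryl 1,3-diketone), leaving the other hydroxyl as the chelated 5-OH.

**Compound list**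
1 | 2',6'-dihydroxyacetophenone [1-(2,6-dihydroxyphenyl)ethan-1-one] | CC(=O)c1c(O)cccc1O | starting material
2 | 1-[2,6-bis(methoxymethoxy)phenyl]ethan-1-one | CC(=O)c1c(OCOC)cccc1OCOC | intermediate
3 | methyl hexadecanoate (methyl palmitate) | CCCCCCCCCCCCCCCC(=O)OC | starting material
4 | sodium 1-[2,6-bis(methoxymethoxy)phenyl]-1,3-dioxooctadecan-2-ide (sodium diketonate) | CCCCCCCCCCCCCCCC(=O)[CH-]C(=O)c1c(OCOC)cccc1OCOC.[Na+] | intermediate
5 | 1-[2,6-bis(methoxymethoxy)phenyl]octadecane-1,3-dione | CCCCCCCCCCCCCCCC(=O)CC(=O)c1c(OCOC)cccc1OCOC | intermediate
6 | 1-(2,6-dihydroxyphenyl)octadecane-1,3-dione | CCCCCCCCCCCCCCCC(=O)CC(=O)c1c(O)cccc1O | intermediate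
7 | 2,5-dihydroxy-2-pentadecylchroman-4-one (racemic hemiketal; its stereocentre is lost on dehydration) | CCCCCCCCCCCCCCCC1(O)CC(=O)c2c(O)cccc2O1 | intermediate
8 | 5-hydroxy-2-pentadecyl-4H-chromen-4-one | CCCCCCCCCCCCCCCc1cc(=O)c2c(O)cccc2o1 | target

**Totals**
Total step count: 3. Longest linear sequence: 3 steps (1 → 2 → 5 → 8).

**Steps most likely to fail, with fallbacks**

Step 2 (most at risk: self-condensation of 3, sluggish acylation of the hindered enolate). The fallback sets out from 2 and comes back at 5. Ketone 2 is deprotonated with LiN(iPr)2 in THF at −78 °C and the lithium enolate is trapped with hexadecanal (CCCCCCCCCCCCCCCC=O, commercial) in a fast, irreversible aldol addition. This gives racemic 1-[2,6-bis(methoxymethoxy)phenyl]-3-hydroxyoctadecan-1-one F1. Its carbinol is then oxidised with Dess–Martin periodinane in NaHCO3-buffered CH2Cl2 at rt, which removes the stereocentre and delivers diketone 5. The C–C bond is thus made by aldol addition to an aldehyde and the oxidation level is adjusted afterwards, so no ester electrophile is needed.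

Step 3 (at risk: stalling at hemiketal 7 or its methyl ketal, or acid-induced retro-Claisen cleavage of the diketone). The fallback sets out from 1 and comes back at 8. Compound 1 and hexadecanal are heated with pyrrolidine in EtOH at reflux (Kabbe condensation: enamine/aldol condensation followed by oxa-Michael ring closure) to give racemic 5-hydroxy-2-pentadecylchroman-4-one F2. This is dehydrogenated with DDQ in 1,4-dioxane at reflux to chromone 8; the stereocentre at C2 disappears. The pyranone ring is closed here by conjugate addition and then oxidised, so no cyclodehydration of a diketone is required.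

Step 1 (least at risk: incomplete protection of the second, hydrogen-bonded hydroxyl). The fallback sets out from 1 and comes back at 6. Unprotected 1 is converted into its trilithium polyanion with LiN(SiMe3)2 (4.5 equiv) in THF at −78 to −10 °C and C-acylated with 3 (−78 °C to rt, then cold dilute HCl). This gives dihydroxy diketone 6 directly, in equilibrium with 7, and the material is then closed to 8 under the conditions of step 3. No compound outside the list arises on this way (none F0). The main route keeps the protecting groups because the protected intermediates are homogeneous in solution and easy to purify.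

**Further compounds**
F0 | step 1 | none | none
F1 | step 2 | 1-[2,6-bis(methoxymethoxy)phenyl]-3-hydroxyoctadecan-1-one (racemic) | CCCCCCCCCCCCCCCC(O)CC(=O)c1c(OCOC)cccc1OCOC
F2 | step 3 | 5-hydroxy-2-pentadecylchroman-4-one (racemic) | CCCCCCCCCCCCCCCC1CC(=O)c2c(O)cccc2O1
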